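Assumption: the target has no stereocentre and no stereogenic double bond, so it is achiral and "the single enantiomer" is simply the compound as drawn (2-hydroxy-3-hexadecyl-5-methoxy-1,4-benzoquinone, C23H38O4).

**Retrosynthetic overview**
1. Target 6 ⇒ 3-hexadecyl-2,5-dihydroxy-1,4-benzoquinone 5, by regioselective O-methylation of the unhindered vinylogous-acid unit next to the ring C–H.
2. 5 ⇒ ring C3–CH2 bond: quinone C3 as an enolonium equivalent (phenyliodonium ylide 2) joined to a nucleophilic hexadecyl group (B-hexadecyl-9-BBN 4, from 1-hexadecene 3). Both carbons are natural donors; the iodine(III) inverts the polarity of the enol carbon.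
3. 2 ⇒ 2,5-dihydroxy-1,4-benzoquinone 1 + PhI(OAc)2.
4. No ring is formed: the quinone ring is bought in 1, and there is no stereochemistry to set.

**Route**

Step 1
Reactants: 1 2,5-dihydroxy-1,4-benzoquinone
Product: 2 5-hydroxy-2-oxido-3-(phenyliodonio)-1,4-benzoquinone (mono phenyliodonium ylide, zwitterion)
Conditions: PhI(OAc)2 (1.0 equiv, added slowly), MeCN–CH2Cl2, 0 °C to rt, dark; ylide filtered off and stored cold
Reagents that add atoms: (diacetoxyiodo)benzene, CC(=O)OI(OC(C)=O)c1ccccc1
Why: The enolic C3 of the vinylogous acid attacks iodine(III) with loss of two AcOH to give the stabilised β-dicarbonyl iodonium ylide (known hydroxyquinone iodonium-ylide formation), and the electron-withdrawing iodonio group deactivates the second enol unit so that one equivalent stops at the mono-ylide.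

Step 2
Reactants: 2 5-hydroxy-2-oxido-3-(phenyliodonio)-1,4-benzoquinone; 3 1-hexadecene
Product: 5 3-hexadecyl-2,5-dihydroxy-1,4-benzoquinone, via B-hexadecyl-9-BBN 4 (not isolated)
Conditions: 3 (1.3 equiv), 9-BBN (1.25 equiv), THF, 0 °C to rt, 4 h; then 2 (1.0 equiv), PdCl2(dppf)·CH2Cl2 (5 mol%), AsPh3 (5 mol%), K3PO4 (3 equiv, 3 M aq.), DMF/THF, rt, dark, Ar; 1 M HCl work-up
Reagents that add atoms: 9-borabicyclo[3.3.1]nonane (9-BBN), [H]B1C2CCCC1CCC2 (its atoms end up in intermediate 4 only, none in 5)
Why: Proposed new method: the ylide carbon, normally the nucleophilic α-carbon of the enolised dicarbonyl, is turned into an enolonium equivalent by the PhI(III) hypernucleofuge, so Pd(0) inserts into the quinonyl C–I(III) bond at rt with loss of PhI, the primary alkyl group is transferred from the base-activated 9-BBN ate complex (4 coming from standard anti-Markovnikov hydroboration of 3), and the wide-bite-angle dppf ligand lets reductive elimination outrun β-hydride elimination; the closest known reaction types are the Pd-catalysed Suzuki–Miyaura arylation of hydroxyquinone phenyliodonium ylides with arylboronic acids and the room-temperature B-alkyl Suzuki–Miyaura coupling of alkenyl iodides, and no stereocentre is formed.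

Step 3
Reactants: 5 3-hexadecyl-2,5-dihydroxy-1,4-benzoquinone
Product: 6 2-hydroxy-3-hexadecyl-5-methoxy-1,4-benzoquinone (target)
Conditions: MeOH (solvent), conc. H2SO4 (cat.), 50 °C, stopped by TLC when 5 is consumed
Reagents that add atoms: methanol, CO
Why: Acid-catalysed addition–elimination of methanol (vinylogous Fischer esterification of a hydroxyquinone) takes place at the unhindered vinylogous-acid unit flanking the ring C–H, whereas the unit flanking the hexadecyl chain is shielded and its ether would be twisted out of conjugation, so the mono-ether with OMe next to H and OH next to the chain is both the kinetic and the thermodynamic product; no stereocentre is involved.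

**Compound list**
1 | 2,5-dihydroxy-1,4-benzoquinone | O=C1C=C(O)C(=O)C=C1O | starting material
2 | 5-hydroxy-2-oxido-3-(phenyliodonio)-1,4-benzoquinone (zwitterionic mono-ylide) | [O-]C1=C([I+]c2ccccc2)C(=O)C(O)=CC1=O | intermediate
3 | 1-hexadecene | CCCCCCCCCCCCCCC=C | starting material
4 | B-hexadecyl-9-BBN (9-hexadecyl-9-borabicyclo[3.3.1]nonane) | CCCCCCCCCCCCCCCCB1C2CCCC1CCC2 | intermediate
5 | 3-hexadecyl-2,5-dihydroxy-1,4-benzoquinone | CCCCCCCCCCCCCCCCC1=C(O)C(=O)C=C(O)C1=O | intermediate
6 | 2-hydroxy-3-hexadecyl-5-methoxy-1,4-benzoquinone | CCCCCCCCCCCCCCCCC1=C(O)C(=O)C=C(OC)C1=O | target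

**Totals**
Total step count: 3 (the hydroboration is run in the same flask as the coupling).
Longest linear sequence: 3 steps (1 → 2 → 5 → 6).

**Steps most likely to fail, with fallbacks**

Step 2 (highest risk). An sp3 alkylborane has not been coupled to such an ylide before. Possible failures are β-hydride elimination, thermal ring contraction of the ylide above rt, and redox between the quinone and boron or palladium species. The fallback sets out from 2 and comes back at 5, and moves to the precedented sp2 coupling followed by saturation. Commercial 1-hexadecyne (CCCCCCCCCCCCCCC#C) is hydroborated with pinacolborane (Cp2Zr(H)Cl cat., neat, rt) to give (E)-2-(hexadec-1-en-1-yl)-4,4,5,5-tetramethyl-1,3,2-dioxaborolane F1. Suzuki coupling of F1 with 2 (Pd(OAc)2, P(t-Bu)3·HBF4, K3PO4 aq., DME, rt) gives 3-[(E)-hexadec-1-enyl]-2,5-dihydroxy-1,4-benzoquinone F2. Hydrogenation (H2, Pd/C, EtOAc) saturates the side chain and reduces the ring to 3-hexadecylbenzene-1,2,4,5-tetrol F3, which reoxidises on stirring in air to 5.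

Step 1. The poorly soluble 1 may give mixtures of mono- and bis-ylide. The fallback sets out from 1 and comes back at 6, and removes the second enol before iodine(III) is introduced. Exhaustive etherification of 1 (MeOH, HCl, reflux) gives 2,5-dimethoxy-1,4-benzoquinone F4. Mono-saponification (1.0 equiv NaOH aq., THF, 0 °C, then H+) gives 2-hydroxy-5-methoxy-1,4-benzoquinone F5; the first-formed anion resists a second hydroxide attack. PhI(OAc)2 (CH2Cl2, rt) then gives the only possible ylide, 5-methoxy-2-oxido-3-(phenyliodonio)-1,4-benzoquinone F6. Coupling F6 with 4 (made from 3 as in step 2, same Pd conditions) delivers 6 directly, making step 3 unnecessary.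

Step 3. Over-methylation or incomplete regioselectivity is possible. The fallback sets out from 5 and comes back at 6, and overshoots before cleaving selectively. Exhaustive O-methylation (Me2SO4, K2CO3, acetone, reflux) gives 3-hexadecyl-2,5-dimethoxy-1,4-benzoquinone F7. Brief treatment with 70% HClO4 in dioxane at rt hydrolyses only the methoxy group next to the alkyl chain, which is twisted out of conjugation and therefore the more labile enol ether, giving 6. This regiochemistry is from recall of related 3-alkyl-2,5-dimethoxyquinones and should be confirmed by NOE on the product.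

**Further compounds**
F1 | step 2 | (E)-2-(hexadec-1-en-1-yl)-4,4,5,5-tetramethyl-1,3,2-dioxaborolane | CCCCCCCCCCCCCC/C=C/B1OC(C)(C)C(C)(C)O1
F2 | step 2 | 3-[(E)-hexadec-1-enyl]-2,5-dihydroxy-1,4-benzoquinone | CCCCCCCCCCCCCC/C=C/C1=C(O)C(=O)C=C(O)C1=O
F3 | step 2 | 3-hexadecylbenzene-1,2,4,5-tetrol | CCCCCCCCCCCCCCCCc1c(O)c(O)cc(O)c1O
F4 | step 1 | 2,5-dimethoxy-1,4-benzoquinone | COC1=CC(=O)C(OC)=CC1=O
F5 | step 1 | 2-hydroxy-5-methoxy-1,4-benzoquinone | COC1=CC(=O)C(O)=CC1=O
F6 | step 1 | 5-methoxy-2-oxido-3-(phenyliodonio)-1,4-benzoquinone (zwitterionic ylide) | COC1=CC(=O)C([O-])=C([I+]c2ccccc2)C1=O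
F7 | step 3 | 3-hexadecyl-2,5-dimethoxy-1,4-benzoquinone | CCCCCCCCCCCCCCCCC1=C(OC)C(=O)C=C(OC)C1=O
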